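## Structural features

The target is a linear proanthocyanidin trimer of three flavan-3-ol units. The top and middle units are (−)-epicatechin 3-O-gallates (2R,3R, 2,3-cis), and the bottom unit is (+)-catechin (2R,3S, 2,3-trans) with a free 3-OH. C4 of the top unit is bonded to C8 of ring A of the middle unit, and C4 of the middle unit is bonded to C6 of ring A of the bottom unit, so the two interflavan bonds differ in regiochemistry. Each upper unit has three contiguous stereocentres, C2 (aryl), C3 (galloyloxy) and C4 (diarylmethine), with 2,3-cis and 3,4-trans relationships. The twelve flavan phenols and six gallate phenols are oxidation-prone, the gallate esters migrate or hydrolyse under base, and the doubly benzylic C4–aryl bonds are acid-labile, so the phenols must stay masked until a neutral last step. The real difficulties are the 4→6 link (C8, not C6, is the intrinsically preferred site of a flavan ring A), the choice of C8 of the middle ring among several nucleophilic aromatic carbons, and the 3,4-trans centre beside a cis 2,3 pair. The key step exploits the position of C4 of the middle unit between C6 of the trioxygenated bottom ring A and the galloyloxy-bearing C3: a cation there is stabilised by both neighbours, and C4a of a 3,5-dioxygenated phenyl ether on O1 can trap it to close ring C of the middle unit.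

## Logic of the disconnections

30 is traced back to 29 by cutting nineteen O–benzyl bonds and two aryl C–Br bonds. All phenols, the bottom 3-OH and the two capped ring A carbons are thus released in one neutral operation. The forward step must be a hydrogenolysis that leaves the benzylic C4–aryl bonds and the two esters intact.

In 29 the bond between C4 of the top unit and C8 of the middle unit is cut, giving 22 and 27. This is the classical polar interflavan disconnection and removes one third of the molecule as a unit derived directly from 23. The forward step needs one nucleophilic carbon only. 22 therefore carries bromine at C8 of its bottom unit and ether-protected oxygens on its middle ring A, which favours C8 over the doubly flanked C6. 27 carries bromine at its own C8 so that it cannot condense with itself.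

In 22 the C4–C4a bond of the middle unit is cut, which opens ring C of that unit and leads to 20. The cut is placed here because the C4–C6 bond to the bottom unit then already exists in the precursor, so the 4→6 regiochemistry is never decided in an intermolecular arylation. The gain is an open-chain 1,2,3-trioxygenated propane whose C1 and C2 centres can be set by reagent control. The forward step needs clean ionisation at the carbinol, ring closure by one of two equivalent ortho carbons, and 3,4-trans delivery. Compared with a design that carries allyl ethers on the nucleophilic ring and later frees its phenols, 20 is changed in two ways: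
- benzyl ethers on the nucleophilic ring, so nothing is unmasked between ring closure and the next coupling;
- bromine at C8 of the bottom unit, which takes over the task of silencing the bottom ring.

In 20 the bond between the carbinol carbon and C6 of the bottom unit is cut, giving 13 and 18. An aryl–metal addition to an aldehyde is chosen because the new carbinol centre is erased later. A phenoxide-directed ortho-hydroxyalkylation was weighed for this bond. It would need a regiodefined mono-phenol of the bottom unit and a phenol alkylation next to a migratory ester afterwards. With 18 the regiochemistry rests on halogen selectivity (iodine at C6, bromine at C8). The forward step must add a hindered aryl nucleophile to an α-acyloxy aldehyde without enolising it.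

13 is simplified to 11 (the formyl group from a vinyl group), 11 to 9 and 10 (ester C–O bond), 9 to 8 (acetal), and 8 through 7 to 6 (three aryl C–O bonds). The aryl ether is cut on the aryl side of oxygen, so that the benzylic C–O bond and its configuration are never broken. Forward, this demands nucleophilic aromatic substitution by a hindered alkoxide and then by benzyloxide on a progressively less activated fluoroarene.

6 is cut at the C1–C2 bond into 3 and 2, and 2 is made from 1. One C–C bond formation sets both stereocentres of the chain with the two oxygens already differentiated (free at C1, acetal at C2) and the aldehyde carbon masked as a vinyl group. The forward step needs syn selectivity and absolute control from the chiral boron ligands.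

18 is traced through 17, 16 and 15 to 14 by cutting the C6–I bond, the C8–Br bond and five O–benzyl bonds. The order of halogenation follows the intrinsic reactivity of ring A (C8 first, then the only remaining carbon, C6).

27 is cut at the ester into 26 and 10. 26 goes back through 25 and 24 to 23 by cutting the C4–O bond, the C8–Br bond and four O–benzyl bonds. The forward oxidation at C4 must place the leaving group trans to the 3-oxygen, so that the ester can later displace it from the rear.

## Other disconnections considered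

Alternative 1: The cut is at the two C2–aryl bonds of the top and middle units, with both rings B introduced last.
- Forward step: the bis(2,3-epoxychroman) A2 would react with the triarylaluminium A3. Each acetal-type epoxide would open at C2 with the aryl group transferred from aluminium on the face of the leaving oxygen, to give the diol A1.
- In favour: two C–C bonds and two stereocentres arise in one operation. The 2,3-cis relationship follows directly from the syn delivery. The two free 3-OH groups appear exactly where the gallates belong.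
- Against: A2 is a trimer-sized bis-enol-ether epoxide that cannot be drawn from 14 or 23 for its upper units, so both interflavan bonds must be built on ring-B-free chromenes. Its epoxides are highly acid-labile and sit next to bulky C4 substituents. A Lewis acidic aluminium reagent is used on a substrate with two ionisable C4–aryl bonds. Two hindered esterifications follow.
- Comparison: on C2 stereocontrol it is the equal of the chosen plan, or better, since substrate-directed syn delivery does not depend on the enantiomeric purity of a reagent. On bond count in the key step it is better. On step economy and on safety of the late intermediates it is weaker, because the skeleton before the key step is longer to make and less stable than 20.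

Alternative 2: The cut is at C4–C4a of the bottom unit.
- Forward step: a Lewis acid would activate the terminal epoxide of A5, and an ortho carbon of its para-substituted, symmetric 3,5-bis(benzyloxy)phenyl ether would attack the CH2 terminus, closing ring C of the bottom unit to give A4.
- In favour: the 4→6 link is encoded in the para substitution, a point on which it is the equal of the chosen plan. No stereocentre is made in the key step. The bottom 3-OH emerges free. Only a hydrogenolysis follows, so the end game is one step shorter than the chosen one.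
- Against: the electrophile is an unbiased epoxide. Attack at the internal carbon (five-membered ring), hydride or aryl shifts, and capture by a neighbouring ester carbonyl would all compete with the six-membered closure at the primary carbon. The reaction is the last skeletal step on a substrate that already holds both acid-labile C4–aryl bonds. A5 needs an aryl ether on an electron-rich phenol that cannot be made by nucleophilic aromatic substitution, so the bottom C2 centre would rest on an invertive benzylic etherification.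
- Comparison: mechanistically it is the same reaction family as the chosen step, with a less stabilised electrophile and no anchimeric guidance. Structurally it is as regiosecure. In step economy after the key step it is better. In reliability of the ring closure it is weaker.

Alternative 3: The cut takes both C4–C8 (interflavan) and C4–C4a of the top unit in one operation.
- Forward step: fluoride would unmask an aryne across C7–C8 of the middle unit of A7. The carbonyl of 13 would add with oxygen at C7 and carbon at C8. The four-membered adduct would open to a quinone methide, and the tethered aryl ether would close ring C of the top unit to give A6.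
- In favour: two C–C bonds and one ring are formed at once. The interflavan position is fixed at C8 by the position of the triple bond, a point on which it is better than the chosen plan, whose step 18 relies on intrinsic C8 preference and bromine caps. 13 serves unchanged as the top building block. Only a hydrogenolysis follows.
- Against: aryne–aldehyde insertions are low-yielding unless the quinone methide is trapped very fast. 13 is an α-acyloxy, β-aryloxy aldehyde that basic fluoride would enolise or deacylate. C4 of the top unit would be set in a neutral conjugate addition without an acyloxonium bridge, so 3,4-trans is not assured. A7 needs the middle–bottom dimer first and then several steps to place the silyl and triflate groups on ring A of its middle unit.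
- Comparison: structurally the most economical in bonds per step, and equal or better in end-game length. It needs something like the chosen key step to reach A7, and it is mechanistically the least secure of the four plans.

Key step: step 13

Remark on the chemistry: the carbinol carbon of 20 is carried as a mixture of epimers because it becomes planar in step 13. 3 and 10 are taken as catalogue compounds.

## Steps

Step 1
Reactants: 1 allyl alcohol
Product: 2 allyl methoxymethyl ether
Conditions: CH2(OMe)2 (excess), LiBr (cat.), TsOH·H2O (cat.), rt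
Reagents that add atoms: dimethoxymethane COCOC
Why: Acid-catalysed acetal exchange between the primary alcohol and dimethoxymethane, driven by the excess of acetal; no stereocentre is involved.

Step 2
Reactants: 2 allyl methoxymethyl ether; 3 3,4-bis(benzyloxy)benzaldehyde
Product: 6 (1R,2R)-1-[3,4-bis(benzyloxy)phenyl]-2-(methoxymethoxy)but-3-en-1-ol, via (Z)-3-(methoxymethoxy)allyllithium 4 (not isolated), via (Z)-3-(methoxymethoxy)allyl-diisopinocampheylborane 5 (not isolated)
Conditions: sBuLi, THF, −78 °C; (−)-Ipc2BOMe; BF3·OEt2; 3, −78 °C; then NaOH, H2O2, 0 °C → rt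
Reagents that add atoms: none
Why: Brown asymmetric γ-alkoxyallylboration: the chelated (Z)-allyllithium 4 is trapped on boron and BF3 removes methoxide to free borane 5, which adds to 3 through a chair six-membered transition state. The Z geometry should translate into the syn relationship, and the isopinocampheyl groups derived from (+)-α-pinene should select the aldehyde face that gives the 1R,2R isomer.

Step 3
Reactants: 6 (1R,2R)-1-[3,4-bis(benzyloxy)phenyl]-2-(methoxymethoxy)but-3-en-1-ol
Product: 7 1-{[(1R,2R)-1-[3,4-bis(benzyloxy)phenyl]-2-(methoxymethoxy)but-3-en-1-yl]oxy}-3,5-difluorobenzene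
Conditions: NaH, 1,3,5-trifluorobenzene, DMF, 0 °C → rt
Reagents that add atoms: 1,3,5-trifluorobenzene Fc1cc(F)cc(F)c1
Why: Nucleophilic aromatic substitution (addition–elimination) of the sodium alkoxide on a fluoroarene activated by two meta fluorines. The bond formed is O–C(aryl), so the benzylic C1–O bond is untouched and C1 is retained.

Step 4
Reactants: 7 1-{[(1R,2R)-1-[3,4-bis(benzyloxy)phenyl]-2-(methoxymethoxy)but-3-en-1-yl]oxy}-3,5-difluorobenzene
Product: 8 1,3-bis(benzyloxy)-5-{[(1R,2R)-1-[3,4-bis(benzyloxy)phenyl]-2-(methoxymethoxy)but-3-en-1-yl]oxy}benzene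
Conditions: BnOH, NaH, NMP, 90 °C
Reagents that add atoms: benzyl alcohol OCc1ccccc1
Why: Two further nucleophilic aromatic substitutions of fluoride by sodium benzyloxide in a dipolar aprotic solvent. The substrate holds only ethers, an acetal and an isolated alkene, and the stereocentres are remote from the reacting carbons.

Step 5
Reactants: 8 1,3-bis(benzyloxy)-5-{[(1R,2R)-1-[3,4-bis(benzyloxy)phenyl]-2-(methoxymethoxy)but-3-en-1-yl]oxy}benzene
Product: 9 (1R,2R)-1-[3,4-bis(benzyloxy)phenyl]-1-[3,5-bis(benzyloxy)phenoxy]but-3-en-2-ol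
Conditions: Me2BBr, CH2Cl2, −78 °C; then THF, aq NaHCO3
Reagents that add atoms: none
Why: Low-temperature Lewis acid cleavage of the acetal-type methoxymethyl ether by bromodimethylborane, which at −78 °C should leave benzyl ethers and the benzylic aryl ether alone. The C2–O bond is not broken, so C2 is retained.

Step 6
Reactants: 9 (1R,2R)-1-[3,4-bis(benzyloxy)phenyl]-1-[3,5-bis(benzyloxy)phenoxy]but-3-en-2-ol; 10 3,4,5-tris(benzyloxy)benzoic acid
Product: 11 (1R,2R)-1-[3,4-bis(benzyloxy)phenyl]-1-[3,5-bis(benzyloxy)phenoxy]but-3-en-2-yl 3,4,5-tris(benzyloxy)benzoate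
Conditions: DCC, DMAP (cat.), CH2Cl2, 0 °C → rt
Reagents that add atoms: none
Why: Steglich esterification of a secondary allylic alcohol; acylation at oxygen does not touch either stereocentre.

Step 7
Reactants: 11 (1R,2R)-1-[3,4-bis(benzyloxy)phenyl]-1-[3,5-bis(benzyloxy)phenoxy]but-3-en-2-yl 3,4,5-tris(benzyloxy)benzoate
Product: 13 (2S,3R)-3-[3,4-bis(benzyloxy)phenyl]-3-[3,5-bis(benzyloxy)phenoxy]-1-oxopropan-2-yl 3,4,5-tris(benzyloxy)benzoate, via 1,2-diol 12 (not isolated)
Conditions: OsO4 (cat.), NaIO4, 2,6-lutidine, dioxane/H2O, rt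
Reagents that add atoms: osmium tetroxide O=[Os](=O)(=O)=O; sodium periodate [Na+].[O-]I(=O)(=O)=O
Why: Lemieux–Johnson oxidative cleavage: dihydroxylation of the terminal alkene to 12 and periodate cleavage in the same flask, buffered by 2,6-lutidine. The aldehyde should be used at once and cold, since its α-hydrogen is activated by the ester. The change of descriptor at C2 is a priority effect only.

Step 8
Reactants: 14 (+)-catechin
Product: 15 5,7,3',4'-tetra-O-benzyl-(+)-catechin
Conditions: BnBr, K2CO3, DMF, rt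
Reagents that add atoms: benzyl bromide BrCc1ccccc1
Why: Williamson etherification of the four phenols under a carbonate base that does not deprotonate the secondary 3-OH.

Step 9
Reactants: 15 5,7,3',4'-tetra-O-benzyl-(+)-catechin
Product: 16 3,5,7,3',4'-penta-O-benzyl-(+)-catechin
Conditions: NaH, BnBr, DMF, 0 °C → rt
Reagents that add atoms: benzyl bromide BrCc1ccccc1
Why: Williamson etherification of the secondary alkoxide; it removes the only acidic proton before the organomagnesium step.

Step 10
Reactants: 16 3,5,7,3',4'-penta-O-benzyl-(+)-catechin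
Product: 17 8-bromo-3,5,7,3',4'-penta-O-benzyl-(+)-catechin
Conditions: NBS, CH2Cl2, −78 → 0 °C
Reagents that add atoms: N-bromosuccinimide O=C1CCC(=O)N1Br
Why: Electrophilic aromatic bromination; in perbenzylated flavan-3-ols C8 is the most reactive carbon of ring A, so one equivalent should cap that position.

Step 11
Reactants: 17 8-bromo-3,5,7,3',4'-penta-O-benzyl-(+)-catechin
Product: 18 8-bromo-6-iodo-3,5,7,3',4'-penta-O-benzyl-(+)-catechin
Conditions: NIS, TFA (cat.), CH2Cl2/MeCN, 0 °C → rt
Reagents that add atoms: N-iodosuccinimide O=C1CCC(=O)N1I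
Why: Electrophilic aromatic iodination at C6, the only remaining CH of the trioxygenated ring A, which is far more activated than the dialkoxyphenyl ring B.

Step 12
Reactants: 18 8-bromo-6-iodo-3,5,7,3',4'-penta-O-benzyl-(+)-catechin; 13 (2S,3R)-3-[3,4-bis(benzyloxy)phenyl]-3-[3,5-bis(benzyloxy)phenoxy]-1-oxopropan-2-yl 3,4,5-tris(benzyloxy)benzoate
Product: 20 (1R,2R,3RS)-1-[3,4-bis(benzyloxy)phenyl]-1-[3,5-bis(benzyloxy)phenoxy]-3-hydroxy-3-[8-bromo-3,5,7,3',4'-penta-O-benzyl-(+)-catechin-6-yl]propan-2-yl 3,4,5-tris(benzyloxy)benzoate, via arylmagnesium chloride 19 (not isolated)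
Conditions: iPrMgCl·LiCl, THF, −40 °C; then 13, LaCl3·2LiCl, THF, −78 °C; AcOH quench at −78 °C
Reagents that add atoms: none
Why: Iodine–magnesium exchange is much faster for the aryl iodide than for the aryl bromide, so 19 forms at C6 only. Its 1,2-addition to the aldehyde, assisted by the oxophilic lanthanum salt and quenched cold to avoid enolisation and acyl transfer, should give the carbinol. The new centre is not controlled and need not be.

Step 13
Reactants: 20 (1R,2R,3RS)-1-[3,4-bis(benzyloxy)phenyl]-1-[3,5-bis(benzyloxy)phenoxy]-3-hydroxy-3-[8-bromo-3,5,7,3',4'-penta-O-benzyl-(+)-catechin-6-yl]propan-2-yl 3,4,5-tris(benzyloxy)benzoate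
Product: 22 5,7,3',4'-tetra-O-benzyl-3-O-[3,4,5-tris(benzyloxy)benzoyl]-(−)-epicatechin-(4β→6)-8-bromo-3,5,7,3',4'-penta-O-benzyl-(+)-catechin, via 1,3-dioxolan-2-ylium ion 21 (not isolated)
Conditions: BF3·OEt2 (2 equiv), CH2Cl2 (0.005 M), −78 → −30 °C; then Et3N, aq NaHCO3
Reagents that add atoms: none
Why: BF3 coordinates the benzylic hydroxyl of 20, and ionisation gives a cation at the future C4 that is delocalised into the bottom ring A (oxygens at C5 and C7 ortho, O1 para) and is captured by the carbonyl oxygen of the C3 ester as the monocyclic 2-aryl-1,3-dioxolan-2-ylium ion 21; because the carbinol configuration is lost, the ion can settle in its more stable form with the bottom aryl and the C2 side chain trans on the five-membered ring, which at this stage is not fused to any other ring. The closest known reaction type is the acid-promoted intramolecular Friedel–Crafts alkylation of an electron-rich arene by a benzylic cation with anchimeric assistance from a vicinal ester, as in acyloxonium-mediated C4 arylation of flavan-3-ol esters. An ortho carbon of the 3,5-bis(benzyloxy)phenyl ether (the two are equivalent by symmetry and the para carbon cannot reach) attacks C4 to form C4–C4a, and loss of a proton restores aromaticity. The ring closed is ring C of the middle unit, a six-membered closure that is 6-endo with respect to the arene, since the attacking C4a=C8a π bond lies inside the new ring. The one new stereocentre, C4, is set by backside opening of the trans acyloxonium bridge, which puts the bottom aryl anti to the galloyloxy group (3,4-trans, 4R). Peri strain between that aryl and the C5 benzyloxy group of the forming ring A favours the same quasi-axial arrangement if part of the reaction runs through the open cation. The interflavan regiochemistry is not at stake because the C4–C6 bond already exists, and the bromine at C8 leaves the bottom ring without any free carbon, so intermolecular alkylation can only involve the hindered middle ring and is suppressed by high dilution. Closure onto ring B of the same unit would give a strained five-membered ring from a much less nucleophilic dialkoxyphenyl group and should not compete.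

Step 14
Reactants: 23 (−)-epicatechin
Product: 24 5,7,3',4'-tetra-O-benzyl-(−)-epicatechin
Conditions: BnBr, K2CO3, DMF, rt
Reagents that add atoms: benzyl bromide BrCc1ccccc1
Why: Williamson etherification of the four phenols; the 3-OH stays free for later esterification.

Step 15
Reactants: 24 5,7,3',4'-tetra-O-benzyl-(−)-epicatechin
Product: 25 8-bromo-5,7,3',4'-tetra-O-benzyl-(−)-epicatechin
Conditions: NBS, CH2Cl2, −78 → 0 °C
Reagents that add atoms: N-bromosuccinimide O=C1CCC(=O)N1Br
Why: Electrophilic bromination at C8, the most reactive ring A carbon; the bromine caps the position through which this unit would otherwise condense with itself in step 18.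

Step 16
Reactants: 25 8-bromo-5,7,3',4'-tetra-O-benzyl-(−)-epicatechin
Product: 26 (2R,3R,4S)-8-bromo-5,7,3',4'-tetra-O-benzyl-4-(2-ethoxyethoxy)-(−)-epicatechin
Conditions: DDQ, 2-ethoxyethanol, CH2Cl2, rt
Reagents that add atoms: 2-ethoxyethanol CCOCCO
Why: Benzylic oxidation by hydride abstraction at C4, followed by capture of the cation by the alcohol on the face opposite the axial 3-OH. This should give the 4β (3,4-trans) ether, a known activation of benzylated flavan-3-ols.

Step 17
Reactants: 26 (2R,3R,4S)-8-bromo-5,7,3',4'-tetra-O-benzyl-4-(2-ethoxyethoxy)-(−)-epicatechin; 10 3,4,5-tris(benzyloxy)benzoic acid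
Product: 27 (2R,3R,4S)-8-bromo-5,7,3',4'-tetra-O-benzyl-4-(2-ethoxyethoxy)-(−)-epicatechin 3-O-[3,4,5-tris(benzyloxy)benzoate]
Conditions: DCC, DMAP, CH2Cl2, rt
Reagents that add atoms: none
Why: Steglich esterification under non-acidic conditions that the C4 ether tolerates; no stereocentre is affected.

Step 18
Reactants: 22 5,7,3',4'-tetra-O-benzyl-3-O-[3,4,5-tris(benzyloxy)benzoyl]-(−)-epicatechin-(4β→6)-8-bromo-3,5,7,3',4'-penta-O-benzyl-(+)-catechin; 27 (2R,3R,4S)-8-bromo-5,7,3',4'-tetra-O-benzyl-4-(2-ethoxyethoxy)-(−)-epicatechin 3-O-[3,4,5-tris(benzyloxy)benzoate]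
Product: 29 8-bromo-5,7,3',4'-tetra-O-benzyl-3-O-[3,4,5-tris(benzyloxy)benzoyl]-(−)-epicatechin-(4β→8)-5,7,3',4'-tetra-O-benzyl-3-O-[3,4,5-tris(benzyloxy)benzoyl]-(−)-epicatechin-(4β→6)-8-bromo-3,5,7,3',4'-penta-O-benzyl-(+)-catechin, via fused acyloxonium ion 28 (not isolated)
Conditions: TMSOTf (0.3 equiv), CH2Cl2, 4 Å MS, −78 → −40 °C; Et3N quench
Reagents that add atoms: none
Why: Lewis acid-mediated interflavan coupling (Friedel–Crafts alkylation): the C4 ether leaves with rear-side help from the 3-O-ester to give the cis-fused acyloxonium ion 28, which the arene opens anti, so the new bond is 3,4-trans (4β). The only unhindered nucleophilic carbon is C8 of the middle unit, since C8 of the bottom unit and C8 of 27 are brominated and C6 of each ether-protected ring is flanked by two benzyloxy groups.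

Step 19
Reactants: 29 8-bromo-5,7,3',4'-tetra-O-benzyl-3-O-[3,4,5-tris(benzyloxy)benzoyl]-(−)-epicatechin-(4β→8)-5,7,3',4'-tetra-O-benzyl-3-O-[3,4,5-tris(benzyloxy)benzoyl]-(−)-epicatechin-(4β→6)-8-bromo-3,5,7,3',4'-penta-O-benzyl-(+)-catechin
Product: 30 (−)-epicatechin 3-O-gallate-(4β→8)-(−)-epicatechin 3-O-gallate-(4β→6)-(+)-catechin (CNP0154615.1)
Conditions: H2 (1 atm), Pd(OH)2/C, NaOAc, THF/MeOH/H2O, rt
Reagents that add atoms: none
Why: Catalytic hydrogenolysis of the nineteen benzyl ethers and hydrodehalogenation of the two aryl bromides in one neutral operation, with acetate buffering the HBr formed so that the acid-labile interflavan bonds are not exposed. No stereocentre is touched.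

## Compound list

1 | allyl alcohol | C=CCO | starting material
2 | allyl methoxymethyl ether | C=CCOCOC | intermediate
3 | 3,4-bis(benzyloxy)benzaldehyde | O=Cc1ccc(OCc9ccccc9)c(OCc9ccccc9)c1 | starting material
4 | (Z)-3-(methoxymethoxy)allyllithium | [Li]C/C=C\OCOC | intermediate
5 | [(Z)-3-(methoxymethoxy)allyl]diisopinocampheylborane (isopinocampheyl groups from (+)-α-pinene) | COCO/C=C\CB([C@@H]1C[C@@H]2C[C@H]([C@H]1C)C2(C)C)[C@@H]1C[C@@H]2C[C@H]([C@H]1C)C2(C)C | intermediate
6 | (1R,2R)-1-[3,4-bis(benzyloxy)phenyl]-2-(methoxymethoxy)but-3-en-1-ol | O[C@H](c1ccc(OCc9ccccc9)c(OCc9ccccc9)c1)[C@H](OCOC)C=C | intermediate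
7 | 1-{[(1R,2R)-1-[3,4-bis(benzyloxy)phenyl]-2-(methoxymethoxy)but-3-en-1-yl]oxy}-3,5-difluorobenzene | Fc1cc(F)cc(c1)O[C@H](c1ccc(OCc9ccccc9)c(OCc9ccccc9)c1)[C@H](OCOC)C=C | intermediate
8 | 1,3-bis(benzyloxy)-5-{[(1R,2R)-1-[3,4-bis(benzyloxy)phenyl]-2-(methoxymethoxy)but-3-en-1-yl]oxy}benzene | C(c9ccccc9)Oc1cc(OCc9ccccc9)cc(c1)O[C@H](c1ccc(OCc9ccccc9)c(OCc9ccccc9)c1)[C@H](OCOC)C=C | intermediate
9 | (1R,2R)-1-[3,4-bis(benzyloxy)phenyl]-1-[3,5-bis(benzyloxy)phenoxy]but-3-en-2-ol | C(c9ccccc9)Oc1cc(OCc9ccccc9)cc(c1)O[C@H](c1ccc(OCc9ccccc9)c(OCc9ccccc9)c1)[C@H](O)C=C | intermediate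
10 | 3,4,5-tris(benzyloxy)benzoic acid | OC(=O)c1cc(OCc9ccccc9)c(OCc9ccccc9)c(OCc9ccccc9)c1 | starting material
11 | (1R,2R)-1-[3,4-bis(benzyloxy)phenyl]-1-[3,5-bis(benzyloxy)phenoxy]but-3-en-2-yl 3,4,5-tris(benzyloxy)benzoate | C(c9ccccc9)Oc1cc(OCc9ccccc9)cc(c1)O[C@H](c1ccc(OCc9ccccc9)c(OCc9ccccc9)c1)[C@H](OC(=O)c1cc(OCc9ccccc9)c(OCc9ccccc9)c(OCc9ccccc9)c1)C=C | intermediate
12 | (2RS,3R,4R)-4-[3,4-bis(benzyloxy)phenyl]-4-[3,5-bis(benzyloxy)phenoxy]-1,2-dihydroxybutan-3-yl 3,4,5-tris(benzyloxy)benzoate | C(c9ccccc9)Oc1cc(OCc9ccccc9)cc(c1)O[C@H](c1ccc(OCc9ccccc9)c(OCc9ccccc9)c1)[C@H](OC(=O)c1cc(OCc9ccccc9)c(OCc9ccccc9)c(OCc9ccccc9)c1)C(O)CO | intermediate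
13 | (2S,3R)-3-[3,4-bis(benzyloxy)phenyl]-3-[3,5-bis(benzyloxy)phenoxy]-1-oxopropan-2-yl 3,4,5-tris(benzyloxy)benzoate | C(c9ccccc9)Oc1cc(OCc9ccccc9)cc(c1)O[C@H](c1ccc(OCc9ccccc9)c(OCc9ccccc9)c1)[C@H](OC(=O)c1cc(OCc9ccccc9)c(OCc9ccccc9)c(OCc9ccccc9)c1)C=O | intermediate
14 | (+)-catechin | O[C@H]1Cc2c(O)cc(O)cc2O[C@@H]1c1ccc(O)c(O)c1 | starting material
15 | 5,7,3',4'-tetra-O-benzyl-(+)-catechin | O[C@H]1Cc2c(OCc9ccccc9)cc(OCc9ccccc9)cc2O[C@@H]1c1ccc(OCc9ccccc9)c(OCc9ccccc9)c1 | intermediate
16 | 3,5,7,3',4'-penta-O-benzyl-(+)-catechin | C(c9ccccc9)O[C@H]1Cc2c(OCc9ccccc9)cc(OCc9ccccc9)cc2O[C@@H]1c1ccc(OCc9ccccc9)c(OCc9ccccc9)c1 | intermediate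
17 | 8-bromo-3,5,7,3',4'-penta-O-benzyl-(+)-catechin | C(c9ccccc9)O[C@H]1Cc2c(OCc9ccccc9)cc(OCc9ccccc9)c(Br)c2O[C@@H]1c1ccc(OCc9ccccc9)c(OCc9ccccc9)c1 | intermediate
18 | 8-bromo-6-iodo-3,5,7,3',4'-penta-O-benzyl-(+)-catechin | C(c9ccccc9)O[C@H]1Cc2c(OCc9ccccc9)c(I)c(OCc9ccccc9)c(Br)c2O[C@@H]1c1ccc(OCc9ccccc9)c(OCc9ccccc9)c1 | intermediate
19 | [8-bromo-3,5,7,3',4'-penta-O-benzyl-(+)-catechin-6-yl]magnesium chloride | C(c9ccccc9)O[C@H]1Cc2c(OCc9ccccc9)c([Mg]Cl)c(OCc9ccccc9)c(Br)c2O[C@@H]1c1ccc(OCc9ccccc9)c(OCc9ccccc9)c1 | intermediate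
20 | (1R,2R,3RS)-1-[3,4-bis(benzyloxy)phenyl]-1-[3,5-bis(benzyloxy)phenoxy]-3-hydroxy-3-[8-bromo-3,5,7,3',4'-penta-O-benzyl-(+)-catechin-6-yl]propan-2-yl 3,4,5-tris(benzyloxy)benzoate | C(c9ccccc9)Oc1cc(OCc9ccccc9)cc(c1)O[C@H](c1ccc(OCc9ccccc9)c(OCc9ccccc9)c1)[C@H](OC(=O)c1cc(OCc9ccccc9)c(OCc9ccccc9)c(OCc9ccccc9)c1)C(O)c1c(OCc9ccccc9)c(Br)c2c(c1OCc9ccccc9)C[C@H](OCc9ccccc9)[C@@H](c1ccc(OCc9ccccc9)c(OCc9ccccc9)c1)O2 | intermediate
21 | trans-4,5-disubstituted 2-[3,4,5-tris(benzyloxy)phenyl]-1,3-dioxolan-2-ylium ion bridging C3 and C4 of the future middle unit | C(c9ccccc9)Oc1cc(OCc9ccccc9)cc(c1)O[C@H](c1ccc(OCc9ccccc9)c(OCc9ccccc9)c1)[C@@H]1OC(c2cc(OCc9ccccc9)c(OCc9ccccc9)c(OCc9ccccc9)c2)=[O+][C@H]1c1c(OCc9ccccc9)c(Br)c2c(c1OCc9ccccc9)C[C@H](OCc9ccccc9)[C@@H](c1ccc(OCc9ccccc9)c(OCc9ccccc9)c1)O2 | intermediate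
22 | 5,7,3',4'-tetra-O-benzyl-3-O-[3,4,5-tris(benzyloxy)benzoyl]-(−)-epicatechin-(4β→6)-8-bromo-3,5,7,3',4'-penta-O-benzyl-(+)-catechin (upper unit 2R,3R,4R) | C(c9ccccc9)Oc1cc(OCc9ccccc9)c2c(c1)O[C@H](c1ccc(OCc9ccccc9)c(OCc9ccccc9)c1)[C@H](OC(=O)c1cc(OCc9ccccc9)c(OCc9ccccc9)c(OCc9ccccc9)c1)[C@H]2c1c(OCc9ccccc9)c(Br)c2c(c1OCc9ccccc9)C[C@H](OCc9ccccc9)[C@@H](c1ccc(OCc9ccccc9)c(OCc9ccccc9)c1)O2 | intermediate
23 | (−)-epicatechin | O[C@@H]1Cc2c(O)cc(O)cc2O[C@@H]1c1ccc(O)c(O)c1 | starting material
24 | 5,7,3',4'-tetra-O-benzyl-(−)-epicatechin | O[C@@H]1Cc2c(OCc9ccccc9)cc(OCc9ccccc9)cc2O[C@@H]1c1ccc(OCc9ccccc9)c(OCc9ccccc9)c1 | intermediate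
25 | 8-bromo-5,7,3',4'-tetra-O-benzyl-(−)-epicatechin | O[C@@H]1Cc2c(OCc9ccccc9)cc(OCc9ccccc9)c(Br)c2O[C@@H]1c1ccc(OCc9ccccc9)c(OCc9ccccc9)c1 | intermediate
26 | (2R,3R,4S)-8-bromo-5,7,3',4'-tetra-O-benzyl-4-(2-ethoxyethoxy)-(−)-epicatechin | O[C@@H]1[C@@H](OCCOCC)c2c(OCc9ccccc9)cc(OCc9ccccc9)c(Br)c2O[C@@H]1c1ccc(OCc9ccccc9)c(OCc9ccccc9)c1 | intermediate
27 | (2R,3R,4S)-8-bromo-5,7,3',4'-tetra-O-benzyl-4-(2-ethoxyethoxy)-(−)-epicatechin 3-O-[3,4,5-tris(benzyloxy)benzoate] | O=C(O[C@@H]1[C@@H](OCCOCC)c2c(OCc9ccccc9)cc(OCc9ccccc9)c(Br)c2O[C@@H]1c1ccc(OCc9ccccc9)c(OCc9ccccc9)c1)c1cc(OCc9ccccc9)c(OCc9ccccc9)c(OCc9ccccc9)c1 | intermediate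
28 | cis-fused 2-[3,4,5-tris(benzyloxy)phenyl]-1,3-dioxolan-2-ylium ion across C3 and C4 of the 8-bromo-tetra-O-benzylepicatechin unit | C1(c5cc(OCc9ccccc9)c(OCc9ccccc9)c(OCc9ccccc9)c5)=[O+][C@@H]2c3c(OCc9ccccc9)cc(OCc9ccccc9)c(Br)c3O[C@H](c3ccc(OCc9ccccc9)c(OCc9ccccc9)c3)[C@@H]2O1 | intermediate
29 | 8-bromo-5,7,3',4'-tetra-O-benzyl-3-O-[3,4,5-tris(benzyloxy)benzoyl]-(−)-epicatechin-(4β→8)-5,7,3',4'-tetra-O-benzyl-3-O-[3,4,5-tris(benzyloxy)benzoyl]-(−)-epicatechin-(4β→6)-8-bromo-3,5,7,3',4'-penta-O-benzyl-(+)-catechin | O=C(O[C@@H]1[C@@H](c2c(OCc9ccccc9)cc(OCc9ccccc9)c3c2O[C@H](c2ccc(OCc9ccccc9)c(OCc9ccccc9)c2)[C@H](OC(=O)c2cc(OCc9ccccc9)c(OCc9ccccc9)c(OCc9ccccc9)c2)[C@H]3c2c(OCc9ccccc9)c(Br)c3c(c2OCc9ccccc9)C[C@H](OCc9ccccc9)[C@@H](c2ccc(OCc9ccccc9)c(OCc9ccccc9)c2)O3)c2c(OCc9ccccc9)cc(OCc9ccccc9)c(Br)c2O[C@@H]1c1ccc(OCc9ccccc9)c(OCc9ccccc9)c1)c1cc(OCc9ccccc9)c(OCc9ccccc9)c(OCc9ccccc9)c1 | intermediate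
30 | (−)-epicatechin 3-O-gallate-(4β→8)-(−)-epicatechin 3-O-gallate-(4β→6)-(+)-catechin (CNP0154615.1) | O=C(O[C@@H]1[C@@H](c2c(O)cc(O)c3c2O[C@H](c2ccc(O)c(O)c2)[C@H](OC(=O)c2cc(O)c(O)c(O)c2)[C@H]3c2c(O)cc3c(c2O)C[C@H](O)[C@@H](c2ccc(O)c(O)c2)O3)c2c(O)cc(O)cc2O[C@@H]1c1ccc(O)c(O)c1)c1cc(O)c(O)c(O)c1 | target

## Step count and least certain steps

Total step count: 19. Longest linear sequence: 11 steps (steps 1 to 7, then 12, 13, 18 and 19).

Step 13 (key step).
- What may go wrong: loss of a proton from C3 of the cation instead of ring closure, ionisation of the benzylic aryl ether at C2, intermolecular alkylation of the middle ring A, or erosion of facial selectivity if the open cation reacts faster than the bridged ion.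
- Fallback: the order of the two bond formations at C4 is reversed. It sets out from 13 and 17 and comes back at 22. 13 would be cyclised on its own by a mild Lewis acid (intramolecular Friedel–Crafts hydroxyalkylation, MgBr2·OEt2, CH2Cl2, −78 °C) to the 4-hydroxyflavan 3-gallate F1. F1 would then be ionised with TMSOTf in the presence of an excess of 17, whose only free ring A carbon is C6, so that anti opening of the fused acyloxonium ion gives 22.

Step 12.
- What may go wrong: deprotonation of the aldehyde at C2 by the hindered arylmagnesium, followed by epimerisation or β-elimination of the aryloxide; or acyl transfer from O2 to the new alkoxide before the quench.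
- Fallback: the ester is introduced after the C–C bond. It sets out from 9 and comes back at 20.
  - 9 would be silylated (Et3SiCl, imidazole) to the triethylsilyl ether F2.
  - F2 would be cleaved as in step 7 to the α-silyloxy aldehyde F3, which has no acyl group to migrate and a less acidic α-hydrogen.
  - Addition of 19 would give the carbinol F4.
  - Buffered fluoride (Bu4NF, AcOH) would free the diol F5.
  - Steglich esterification with 10 should take place at the unhindered C2 hydroxyl, not at the carbinol flanked by two ortho benzyloxy groups, and so give 20.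

Step 4.
- What may go wrong: a slow third fluoride displacement on a ring that already carries two alkoxy groups, leaving time for base-induced migration of the terminal double bond or for elimination.
- Fallback: the aryl ether is made by copper catalysis in place of the two substitutions. It sets out from 6 and comes back at 8. 5-Iodoresorcinol would be benzylated (BnBr, K2CO3) to 1-iodo-3,5-bis(benzyloxy)benzene F6. F6 would be coupled with 6 in an Ullmann-type etherification (CuI, 3,4,7,8-tetramethyl-1,10-phenanthroline, Cs2CO3, toluene, 110 °C). This also forms the O–C(aryl) bond and so retains C1.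

Step 18.
- What may go wrong: slow capture of the hindered acyloxonium ion by C8 of a nucleophile that carries a large ester and a C4 aryl group, with orthoester formation or elimination taking over; or partial attack at C6 of the middle ring.
- Fallback: the top ester is introduced after the interflavan bond. It sets out from 26 and 22 and comes back at 29. 26, with its free 3-OH, would be coupled with 22 under TMSOTf; the smaller electrophile should still react trans to the axial 3-OH and give the trimer with a free top 3-OH F7. Steglich esterification of F7 with 10 would give 29.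

## Further compounds

F1 | step 13 | (2R,3R,4RS)-5,7-bis(benzyloxy)-2-[3,4-bis(benzyloxy)phenyl]-4-hydroxychroman-3-yl 3,4,5-tris(benzyloxy)benzoate | C(c9ccccc9)Oc1cc(OCc9ccccc9)c2c(c1)O[C@H](c1ccc(OCc9ccccc9)c(OCc9ccccc9)c1)[C@H](OC(=O)c1cc(OCc9ccccc9)c(OCc9ccccc9)c(OCc9ccccc9)c1)C2O
F2 | step 12 | triethylsilyl ether of 9, (1R,2R) | C(c9ccccc9)Oc1cc(OCc9ccccc9)cc(c1)O[C@H](c1ccc(OCc9ccccc9)c(OCc9ccccc9)c1)[C@H](O[Si](CC)(CC)CC)C=C
F3 | step 12 | (2S,3R)-3-[3,4-bis(benzyloxy)phenyl]-3-[3,5-bis(benzyloxy)phenoxy]-2-(triethylsilyloxy)propanal | C(c9ccccc9)Oc1cc(OCc9ccccc9)cc(c1)O[C@H](c1ccc(OCc9ccccc9)c(OCc9ccccc9)c1)[C@H](O[Si](CC)(CC)CC)C=O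
F4 | step 12 | (1R,2R,3RS)-1-[3,4-bis(benzyloxy)phenyl]-1-[3,5-bis(benzyloxy)phenoxy]-2-(triethylsilyloxy)-3-[8-bromo-3,5,7,3',4'-penta-O-benzyl-(+)-catechin-6-yl]propan-3-ol | C(c9ccccc9)Oc1cc(OCc9ccccc9)cc(c1)O[C@H](c1ccc(OCc9ccccc9)c(OCc9ccccc9)c1)[C@H](O[Si](CC)(CC)CC)C(O)c1c(OCc9ccccc9)c(Br)c2c(c1OCc9ccccc9)C[C@H](OCc9ccccc9)[C@@H](c1ccc(OCc9ccccc9)c(OCc9ccccc9)c1)O2
F5 | step 12 | (1R,2R,3RS)-1-[3,4-bis(benzyloxy)phenyl]-1-[3,5-bis(benzyloxy)phenoxy]-3-[8-bromo-3,5,7,3',4'-penta-O-benzyl-(+)-catechin-6-yl]propane-2,3-diol | C(c9ccccc9)Oc1cc(OCc9ccccc9)cc(c1)O[C@H](c1ccc(OCc9ccccc9)c(OCc9ccccc9)c1)[C@H](O)C(O)c1c(OCc9ccccc9)c(Br)c2c(c1OCc9ccccc9)C[C@H](OCc9ccccc9)[C@@H](c1ccc(OCc9ccccc9)c(OCc9ccccc9)c1)O2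
F6 | step 4 | 1-iodo-3,5-bis(benzyloxy)benzene | Ic1cc(OCc9ccccc9)cc(OCc9ccccc9)c1
F7 | step 18 | 8-bromo-5,7,3',4'-tetra-O-benzyl-(−)-epicatechin-(4β→8)-5,7,3',4'-tetra-O-benzyl-3-O-[3,4,5-tris(benzyloxy)benzoyl]-(−)-epicatechin-(4β→6)-8-bromo-3,5,7,3',4'-penta-O-benzyl-(+)-catechin | O[C@@H]1[C@@H](c2c(OCc9ccccc9)cc(OCc9ccccc9)c3c2O[C@H](c2ccc(OCc9ccccc9)c(OCc9ccccc9)c2)[C@H](OC(=O)c2cc(OCc9ccccc9)c(OCc9ccccc9)c(OCc9ccccc9)c2)[C@H]3c2c(OCc9ccccc9)c(Br)c3c(c2OCc9ccccc9)C[C@H](OCc9ccccc9)[C@@H](c2ccc(OCc9ccccc9)c(OCc9ccccc9)c2)O3)c2c(OCc9ccccc9)cc(OCc9ccccc9)c(Br)c2O[C@@H]1c1ccc(OCc9ccccc9)c(OCc9ccccc9)c1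
A1 | alternative 1 | benzyl-protected trimer with free 3-OH on the top and middle units and 3-O-benzyl on the catechin unit | O[C@@H]1[C@@H](c2c(OCc9ccccc9)cc(OCc9ccccc9)c3c2O[C@H](c2ccc(OCc9ccccc9)c(OCc9ccccc9)c2)[C@H](O)[C@H]3c2c(OCc9ccccc9)cc3c(c2OCc9ccccc9)C[C@H](OCc9ccccc9)[C@@H](c2ccc(OCc9ccccc9)c(OCc9ccccc9)c2)O3)c2c(OCc9ccccc9)cc(OCc9ccccc9)cc2O[C@@H]1c1ccc(OCc9ccccc9)c(OCc9ccccc9)c1
A2 | alternative 1 | benzyl-protected bis(2,3-epoxychroman) trimer core without ring B on the top and middle units, each epoxide on the face of the later 3-OH | O1[C@@H]2[C@@H](c3c(OCc9ccccc9)cc(OCc9ccccc9)c4c3O[C@@H]3O[C@@H]3[C@H]4c3c(OCc9ccccc9)cc4c(c3OCc9ccccc9)C[C@H](OCc9ccccc9)[C@@H](c3ccc(OCc9ccccc9)c(OCc9ccccc9)c3)O4)c3c(OCc9ccccc9)cc(OCc9ccccc9)cc3O[C@H]12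
A3 | alternative 1 | tris[3,4-bis(benzyloxy)phenyl]aluminium | [Al](c1ccc(OCc9ccccc9)c(OCc9ccccc9)c1)(c1ccc(OCc9ccccc9)c(OCc9ccccc9)c1)c1ccc(OCc9ccccc9)c(OCc9ccccc9)c1
A4 | alternative 2 | octadeca-O-benzyl target with free 3-OH on the catechin unit | O=C(O[C@@H]1[C@@H](c2c(OCc9ccccc9)cc(OCc9ccccc9)c3c2O[C@H](c2ccc(OCc9ccccc9)c(OCc9ccccc9)c2)[C@H](OC(=O)c2cc(OCc9ccccc9)c(OCc9ccccc9)c(OCc9ccccc9)c2)[C@H]3c2c(OCc9ccccc9)cc3c(c2OCc9ccccc9)C[C@H](O)[C@@H](c2ccc(OCc9ccccc9)c(OCc9ccccc9)c2)O3)c2c(OCc9ccccc9)cc(OCc9ccccc9)cc2O[C@@H]1c1ccc(OCc9ccccc9)c(OCc9ccccc9)c1)c1cc(OCc9ccccc9)c(OCc9ccccc9)c(OCc9ccccc9)c1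
A5 | alternative 2 | benzyl-protected top–middle bis-gallate whose middle C4 carries a 2,6-bis(benzyloxy)-4-{(R)-[3,4-bis(benzyloxy)phenyl][(2S)-oxiran-2-yl]methoxy}phenyl group | O=C(O[C@@H]1[C@@H](c2c(OCc9ccccc9)cc(OCc9ccccc9)c3c2O[C@H](c2ccc(OCc9ccccc9)c(OCc9ccccc9)c2)[C@H](OC(=O)c2cc(OCc9ccccc9)c(OCc9ccccc9)c(OCc9ccccc9)c2)[C@H]3c2c(OCc9ccccc9)cc(O[C@H](c4ccc(OCc9ccccc9)c(OCc9ccccc9)c4)[C@@H]4CO4)cc2OCc9ccccc9)c2c(OCc9ccccc9)cc(OCc9ccccc9)cc2O[C@@H]1c1ccc(OCc9ccccc9)c(OCc9ccccc9)c1)c1cc(OCc9ccccc9)c(OCc9ccccc9)c(OCc9ccccc9)c1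
A6 | alternative 3 | octadeca-O-benzyl target with free 7-OH on the middle unit | O=C(O[C@@H]1[C@@H](c2c(O)cc(OCc9ccccc9)c3c2O[C@H](c2ccc(OCc9ccccc9)c(OCc9ccccc9)c2)[C@H](OC(=O)c2cc(OCc9ccccc9)c(OCc9ccccc9)c(OCc9ccccc9)c2)[C@H]3c2c(OCc9ccccc9)cc3c(c2OCc9ccccc9)C[C@H](OCc9ccccc9)[C@@H](c2ccc(OCc9ccccc9)c(OCc9ccccc9)c2)O3)c2c(OCc9ccccc9)cc(OCc9ccccc9)cc2O[C@@H]1c1ccc(OCc9ccccc9)c(OCc9ccccc9)c1)c1cc(OCc9ccccc9)c(OCc9ccccc9)c(OCc9ccccc9)c1
A7 | alternative 3 | benzyl-protected middle–bottom dimer with 7-O-trifluoromethanesulfonyl and 8-trimethylsilyl groups on the middle unit | O=S(=O)(C(F)(F)F)Oc1cc(OCc9ccccc9)c2c(c1[Si](C)(C)C)O[C@H](c1ccc(OCc9ccccc9)c(OCc9ccccc9)c1)[C@H](OC(=O)c1cc(OCc9ccccc9)c(OCc9ccccc9)c(OCc9ccccc9)c1)[C@H]2c1c(OCc9ccccc9)cc2c(c1OCc9ccccc9)C[C@H](OCc9ccccc9)[C@@H](c1ccc(OCc9ccccc9)c(OCc9ccccc9)c1)O2
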